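**Plan**

- The target is a γ-lactone (O1, C2 carbonyl, C3, C4, C5) with a 4-hydroxy-3-methoxybenzyl group on C3 and the carbinol carbon CH(OH)Ar (Ar = 3,4-dimethoxyphenyl) on C4. The retrosynthesis cuts the C3–benzyl bond first (enolate alkylation). It then trades the carbinol C–O bond for a temporary C3–carbinol-carbon bond. Last, it cuts C3–C4 and that temporary bond together (carbene addition to an alkene).
- Enabling feature: the carbinol carbon sits 1,3 to C3 through C4. The temporary bond therefore closes a three-membered ring C3–C4–C(carbinol) fused to the lactone, with the dimethoxyphenyl ring as donor and the lactone carbonyl as acceptor.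
- Forward: aryl iodide and propargyl alcohol give the Z-cinnamyl alcohol and then its diazoacetate. The lactone and the cyclopropane close together in step 5, and water opens the cyclopropane in step 6. The vanillin-derived benzyl bromide is joined at C3 in step 11, and one desilylation finishes the route.
- Stereochemistry: C4 comes from the chiral rhodium catalyst (alkene face). The carbinol centre comes from the Z alkene geometry (endo aryl) followed by inversion in the ring opening. C3 comes from alkylation anti to the C4 substituent.

Key step: step 5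

Assumption: Rh2(5R-MEPY)4 is taken to give the (1S,5R) lactone series from Z-allylic diazoacetates and its 5S antipode the mirror image; both antipodes are available, so the sense can be corrected without changing the route.

**Route**

Step 1
Reactants: 1 4-iodo-1,2-dimethoxybenzene; 2 prop-2-yn-1-ol
Product: 3 3-(3,4-dimethoxyphenyl)prop-2-yn-1-ol
Conditions: PdCl2(PPh3)2 (2 mol %), CuI (4 mol %), Et3N, THF, rt
Reagents that add atoms: none
Why: Sonogashira coupling of an aryl iodide with a terminal alkyne, which tolerates the free propargylic hydroxyl and creates no stereocentre.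

Step 2
Reactants: 3 3-(3,4-dimethoxyphenyl)prop-2-yn-1-ol
Product: 4 (Z)-3-(3,4-dimethoxyphenyl)prop-2-en-1-ol
Conditions: H2 (1 atm), Pd/CaCO3 poisoned with Pb(OAc)2 (Lindlar catalyst), quinoline, EtOAc, rt, stopped after one equivalent of H2
Reagents that add atoms: none
Why: Lindlar semihydrogenation delivers both hydrogens to one face of the alkyne on the poisoned surface, so the Z alkene should result.

Step 3
Reactants: 4 (Z)-3-(3,4-dimethoxyphenyl)prop-2-en-1-ol; 5 bromoacetyl bromide
Product: 6 (Z)-3-(3,4-dimethoxyphenyl)prop-2-en-1-yl 2-bromoacetate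
Conditions: NaHCO3, MeCN, 0 °C
Reagents that add atoms: none
Why: O-acylation of a primary allylic alcohol by an acid bromide, with the mild insoluble base taking up HBr so that the Z alkene is not isomerised.

Step 4
Reactants: 6 (Z)-3-(3,4-dimethoxyphenyl)prop-2-en-1-yl 2-bromoacetate
Product: 8 (Z)-3-(3,4-dimethoxyphenyl)prop-2-en-1-yl 2-diazoacetate, via alkylated bis-sulfonylhydrazide 7 (not isolated)
Conditions: TsNHNHTs (2 equiv), DBU (5 equiv), THF, 0 °C
Reagents that add atoms: N,N'-ditosylhydrazine, Cc1ccc(cc1)S(=O)(=O)NNS(=O)(=O)c1ccc(C)cc1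
Why: Diazoacetate synthesis from a bromoacetate: N-alkylation of the ditosylhydrazine anion followed by two base-induced eliminations of p-toluenesulfinate, under conditions too mild to affect the alkene.

Step 5
Reactants: 8 (Z)-3-(3,4-dimethoxyphenyl)prop-2-en-1-yl 2-diazoacetate
Product: 9 (1S,5R,6S)-6-(3,4-dimethoxyphenyl)-3-oxabicyclo[3.1.0]hexan-2-one (aryl endo)
Conditions: Rh2(5R-MEPY)4 (1 mol %; MEPY = methyl 2-oxopyrrolidine-5-carboxylate, a dimer of divalent rhodium with four bridging carboxamidates), CH2Cl2, reflux, slow addition of 8 by syringe pump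
Reagents that add atoms: none
Why: The catalyst takes N2 from the diazoacetate to give an electrophilic rhodium-bound carbene, which adds to the tethered Z alkene in a concerted but asynchronous [2+1] step; this is the known enantioselective intramolecular cyclopropanation of allylic diazoacetates by chiral dirhodium carboxamidates. The five-membered lactone closes as the carbene carbon bonds to the nearer alkene carbon through the ester tether (the C3–C4 bond of the target lactone), which allows only the cis ring fusion, and the cyclopropane closes in the same event as the carbene carbon bonds to the benzylic carbon (the temporary C3–carbinol-carbon bond). C1 and C5 (bicycle numbering) are set together by the alkene face that the chiral carboxamidate ligands present to the carbene (catalyst control), and C6 is fixed relative to them by the stereospecific syn addition, the Z geometry placing the aryl group endo. The step needs high enantioface selectivity and cyclopropanation in preference to carbene dimerisation or attack on the electron-rich arene; Z-disubstituted allylic diazoacetates are the best-matched substrates for this catalyst family, the carboxamidate ligands temper the carbene, and slow addition keeps the diazo concentration low.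

Step 6
Reactants: 9 (1S,5R,6S)-6-(3,4-dimethoxyphenyl)-3-oxabicyclo[3.1.0]hexan-2-one
Product: 10 (R)-4-[(S)-(3,4-dimethoxyphenyl)(hydroxy)methyl]dihydrofuran-2(3H)-one
Conditions: Sc(OTf)3 (10 mol %), H2O (10 equiv), 1,4-dioxane, rt to 40 °C
Reagents that add atoms: water, O
Why: Proposed new method: Sc(OTf)3 on the lactone carbonyl polarises the fused C1–C6 bond, which lies nearly parallel to the carbonyl π system and carries the strongly donating dimethoxyphenyl group at C6, so water should attack C6 from the side opposite C1 in an SN2-like transition state and release the scandium enolate, which is protonated to the C3 methylene; this inverts C6, leaves C5 untouched and so turns the endo aryl geometry into the (S)-carbinol beside the (R)-C4 centre; the closest known reaction type is the Lewis-acid-catalysed SN2 ring opening of 2-arylcyclopropane-1,1-diesters by heteroatom nucleophiles with inversion at the aryl-bearing carbon, together with acid-promoted openings of aryl cyclopropyl ketones by oxygen nucleophiles.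

Step 7
Reactants: 10 (R)-4-[(S)-(3,4-dimethoxyphenyl)(hydroxy)methyl]dihydrofuran-2(3H)-one
Product: 11 (R)-4-[(S)-(3,4-dimethoxyphenyl)(triethylsilyloxy)methyl]dihydrofuran-2(3H)-one
Conditions: Et3SiCl, imidazole, CH2Cl2, 0 °C
Reagents that add atoms: chlorotriethylsilane, CC[Si](Cl)(CC)CC
Why: Silyl ether formation with a silyl chloride and imidazole masks the only acidic hydroxyl before enolate chemistry under near-neutral conditions that touch no stereocentre.

Step 8
Reactants: 12 vanillin
Product: 13 4-(tert-butyldimethylsilyloxy)-3-methoxybenzaldehyde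
Conditions: t-BuMe2SiCl, imidazole, DMF, rt
Reagents that add atoms: tert-butyldimethylsilyl chloride, CC(C)(C)[Si](C)(C)Cl
Why: Silylation of a phenol with a silyl chloride and imidazole, a standard protection that the aldehyde tolerates.

Step 9
Reactants: 13 4-(tert-butyldimethylsilyloxy)-3-methoxybenzaldehyde
Product: 14 [4-(tert-butyldimethylsilyloxy)-3-methoxyphenyl]methanol
Conditions: NaBH4, MeOH, 0 °C
Reagents that add atoms: none
Why: Borohydride reduction of an aryl aldehyde to the benzylic alcohol, kept short and cold so that the aryl silyl ether survives.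

Step 10
Reactants: 14 [4-(tert-butyldimethylsilyloxy)-3-methoxyphenyl]methanol
Product: 15 [4-(bromomethyl)-2-methoxyphenoxy](tert-butyl)dimethylsilane
Conditions: CBr4, PPh3, CH2Cl2, 0 °C; used without storage
Reagents that add atoms: carbon tetrabromide, BrC(Br)(Br)Br
Why: Appel bromination converts the benzylic alcohol into the bromide under neutral conditions that avoid HBr and so spare the aryl silyl ether.

Step 11
Reactants: 11 (R)-4-[(S)-(3,4-dimethoxyphenyl)(triethylsilyloxy)methyl]dihydrofuran-2(3H)-one; 15 [4-(bromomethyl)-2-methoxyphenoxy](tert-butyl)dimethylsilane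
Product: 17 (3R,4R)-3-[4-(tert-butyldimethylsilyloxy)-3-methoxybenzyl]-4-[(S)-(3,4-dimethoxyphenyl)(triethylsilyloxy)methyl]dihydrofuran-2(3H)-one, via lithium enolate 16 (not isolated)
Conditions: LiN(SiMe3)2, THF, −78 °C; then 15, DMPU, −78 to −40 °C
Reagents that add atoms: none
Why: Kinetic C-alkylation of a β-substituted γ-butyrolactone lithium enolate (SN2 on a benzylic bromide), in which the bromide approaches the enolate face anti to the bulky C4 substituent and so sets C3 as R, trans to C4, the established outcome for this lactone class.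

Step 12
Reactants: 17 (3R,4R)-3-[4-(tert-butyldimethylsilyloxy)-3-methoxybenzyl]-4-[(S)-(3,4-dimethoxyphenyl)(triethylsilyloxy)methyl]dihydrofuran-2(3H)-one
Product: 18 (3R,4R)-4-[(S)-(3,4-dimethoxyphenyl)(hydroxy)methyl]-3-(4-hydroxy-3-methoxybenzyl)dihydrofuran-2(3H)-one
Conditions: Bu4NF, AcOH (1:1), THF, 0 °C to rt
Reagents that add atoms: none
Why: Fluoride-mediated cleavage of the aryl and the alkyl silyl ether, buffered with acetic acid so that neither a phenoxide nor the benzylic alkoxide persists, which guards against translactonisation and C3 epimerisation.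

**Compound list**

1 | 4-iodo-1,2-dimethoxybenzene | COc1ccc(I)cc1OC | starting material
2 | prop-2-yn-1-ol | C#CCO | starting material
3 | 3-(3,4-dimethoxyphenyl)prop-2-yn-1-ol | COc1ccc(C#CCO)cc1OC | intermediate
4 | (Z)-3-(3,4-dimethoxyphenyl)prop-2-en-1-ol | COc1ccc(/C=C\CO)cc1OC | intermediate
5 | bromoacetyl bromide | O=C(Br)CBr | starting material
6 | (Z)-3-(3,4-dimethoxyphenyl)prop-2-en-1-yl 2-bromoacetate | COc1ccc(/C=C\COC(=O)CBr)cc1OC | intermediate
7 | (Z)-3-(3,4-dimethoxyphenyl)prop-2-en-1-yl 2-[1,2-bis(4-methylphenylsulfonyl)hydrazin-1-yl]acetate | COc1ccc(/C=C\COC(=O)CN(NS(=O)(=O)c2ccc(C)cc2)S(=O)(=O)c2ccc(C)cc2)cc1OC | intermediate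
8 | (Z)-3-(3,4-dimethoxyphenyl)prop-2-en-1-yl 2-diazoacetate | COc1ccc(/C=C\COC(=O)C=[N+]=[N-])cc1OC | intermediate
9 | (1S,5R,6S)-6-(3,4-dimethoxyphenyl)-3-oxabicyclo[3.1.0]hexan-2-one | O=C1OC[C@@H]2[C@H](c3ccc(OC)c(OC)c3)[C@H]12 | intermediate
10 | (R)-4-[(S)-(3,4-dimethoxyphenyl)(hydroxy)methyl]dihydrofuran-2(3H)-one | O=C1C[C@H](CO1)[C@H](O)c1ccc(OC)c(OC)c1 | intermediate
11 | (R)-4-[(S)-(3,4-dimethoxyphenyl)(triethylsilyloxy)methyl]dihydrofuran-2(3H)-one | O=C1C[C@H](CO1)[C@H](O[Si](CC)(CC)CC)c1ccc(OC)c(OC)c1 | intermediate
12 | vanillin (4-hydroxy-3-methoxybenzaldehyde) | COc1cc(C=O)ccc1O | starting material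
13 | 4-(tert-butyldimethylsilyloxy)-3-methoxybenzaldehyde | COc1cc(C=O)ccc1O[Si](C)(C)C(C)(C)C | intermediate
14 | [4-(tert-butyldimethylsilyloxy)-3-methoxyphenyl]methanol | COc1cc(CO)ccc1O[Si](C)(C)C(C)(C)C | intermediate
15 | [4-(bromomethyl)-2-methoxyphenoxy](tert-butyl)dimethylsilane | COc1cc(CBr)ccc1O[Si](C)(C)C(C)(C)C | intermediate
16 | lithium (R)-4-[(S)-(3,4-dimethoxyphenyl)(triethylsilyloxy)methyl]-4,5-dihydrofuran-2-olate (lithium enolate of 11) | [Li+].[O-]C1=C[C@H](CO1)[C@H](O[Si](CC)(CC)CC)c1ccc(OC)c(OC)c1 | intermediate
17 | (3R,4R)-3-[4-(tert-butyldimethylsilyloxy)-3-methoxybenzyl]-4-[(S)-(3,4-dimethoxyphenyl)(triethylsilyloxy)methyl]dihydrofuran-2(3H)-one | COc1cc(C[C@H]2C(=O)OC[C@@H]2[C@H](O[Si](CC)(CC)CC)c2ccc(OC)c(OC)c2)ccc1O[Si](C)(C)C(C)(C)C | intermediate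
18 | (3R,4R)-4-[(S)-(3,4-dimethoxyphenyl)(hydroxy)methyl]-3-(4-hydroxy-3-methoxybenzyl)dihydrofuran-2(3H)-one | COc1cc(C[C@H]2C(=O)OC[C@@H]2[C@H](O)c2ccc(OC)c(OC)c2)ccc1O | target

**Step count**

Total: 12 steps. Longest linear sequence: 9 steps (steps 1–7, 11 and 12, from 4-iodo-1,2-dimethoxybenzene); the three-step branch from vanillin (steps 8–10) joins at step 11.

**Steps most likely to fail**

1. Step 6 (proposed new method). The dimethoxyphenyl donor may let the C1–C6 bond ionise before water is delivered. A free benzylic cation would erode the inversion, could re-close to the exo cyclopropane or be captured by the carbonyl oxygen, and the product carbinol could itself re-ionise under the Lewis acid. The fallback uses known chemistry and gives up stereospecificity in the opening. It sets out from 9, which is hydrated without demand on the stereochemical course (TfOH cat. in aqueous hexafluoroisopropanol, the ionising regime known for aryl cyclopropanes with one carbonyl acceptor). This gives 10 mixed with its carbinol epimer (R)-4-[(R)-(3,4-dimethoxyphenyl)(hydroxy)methyl]dihydrofuran-2(3H)-one F1. The mixture is oxidised with Dess–Martin periodinane (NaHCO3-buffered, CH2Cl2) to the aryl ketone (R)-4-(3,4-dimethoxybenzoyl)dihydrofuran-2(3H)-one F2, conditions under which the C4 centre α to the ketone should not epimerise. Corey–Bakshi–Shibata reduction of F2 with the (R)-2-methyl-oxazaborolidine and BH3·SMe2 at low temperature (reagent control, aryl as the large group) should then give the (S)-carbinol and return to the route at 10.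

2. Step 12. If the medium turns basic, the freed benzylic oxygen can attack the lactone carbonyl and translactonise to the 5-aryl-4-(hydroxymethyl) isomer; if it turns acidic, the carbinol can ionise. The fallback changes the protecting-group plan so that the phenol is freed by neutral hydrogenolysis. It sets out from 11: the enolate 16 is alkylated with 4-(benzyloxy)-3-methoxybenzyl bromide F3 (made from commercial 4-(benzyloxy)-3-methoxybenzyl alcohol with PBr3) to give (3R,4R)-3-[4-(benzyloxy)-3-methoxybenzyl]-4-[(S)-(3,4-dimethoxyphenyl)(triethylsilyloxy)methyl]dihydrofuran-2(3H)-one F4. The triethylsilyl ether is removed with HF·pyridine in THF/pyridine at 0 °C, where no alkoxide forms, to give (3R,4R)-3-[4-(benzyloxy)-3-methoxybenzyl]-4-[(S)-(3,4-dimethoxyphenyl)(hydroxy)methyl]dihydrofuran-2(3H)-one F5. Hydrogenolysis of the benzyl ether (H2, 1 atm, Pd/C, EtOAc, rt, stopped at full conversion to spare the benzylic alcohol) comes back to the route at 18.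

3. Step 2. Over-reduction to the saturated alcohol and Z-to-E isomerisation on the catalyst surface would lower the geometric purity. Any E alkene ends as the exo-aryl lactone and hence as the wrong carbinol epimer. The fallback builds the Z alkene by cross-coupling with retention instead of by hydrogenation. It sets out from 2: iodination of the alkyne terminus (N-iodosuccinimide, AgNO3 cat., acetone) gives 3-iodoprop-2-yn-1-ol F6. Diimide reduction (2-nitrobenzenesulfonylhydrazide, Et3N) gives (Z)-3-iodoprop-2-en-1-ol F7. Suzuki–Miyaura coupling of F7 with commercial 3,4-dimethoxyphenylboronic acid (Pd(PPh3)4, aqueous K2CO3, THF) should proceed with retention of geometry and comes back to the route at 4.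

**Further compounds**

F1 | step 6 | (R)-4-[(R)-(3,4-dimethoxyphenyl)(hydroxy)methyl]dihydrofuran-2(3H)-one | O=C1C[C@H](CO1)[C@@H](O)c1ccc(OC)c(OC)c1
F2 | step 6 | (R)-4-(3,4-dimethoxybenzoyl)dihydrofuran-2(3H)-one | O=C1C[C@H](CO1)C(=O)c1ccc(OC)c(OC)c1
F3 | step 12 | 4-(benzyloxy)-3-methoxybenzyl bromide | COc1cc(CBr)ccc1OCc1ccccc1
F4 | step 12 | (3R,4R)-3-[4-(benzyloxy)-3-methoxybenzyl]-4-[(S)-(3,4-dimethoxyphenyl)(triethylsilyloxy)methyl]dihydrofuran-2(3H)-one | COc1cc(C[C@H]2C(=O)OC[C@@H]2[C@H](O[Si](CC)(CC)CC)c2ccc(OC)c(OC)c2)ccc1OCc1ccccc1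
F5 | step 12 | (3R,4R)-3-[4-(benzyloxy)-3-methoxybenzyl]-4-[(S)-(3,4-dimethoxyphenyl)(hydroxy)methyl]dihydrofuran-2(3H)-one | COc1cc(C[C@H]2C(=O)OC[C@@H]2[C@H](O)c2ccc(OC)c(OC)c2)ccc1OCc1ccccc1
F6 | step 2 | 3-iodoprop-2-yn-1-ol | OCC#CI
F7 | step 2 | (Z)-3-iodoprop-2-en-1-ol | OC/C=C\I
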